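(All runs were computed from invented constants; the scatter is artificial.)

Don't reach for a half-life here: it belongs to a curve that flattens, and the Qa readings of theta, eta and beta fall close to straight lines.

common to all: Qc 0.36 mM

|  | Qa | Qb | temperature | remark | time |
|---|---|---|---|---|---|
| theta | 36 mM | 24 mM | 65 °C | run made earlier |  |
| eta | 36 mM | 54 mM | 78 °C | run made earlier |  |
| beta | 72 mM | 36 mM | 65 °C | run made earlier |  |
| west | 36 mM | 36.0 mM | 70 °C |  | 3.0 h |
| south-west | 36 mM | 36.0 mM | 85 °C |  | 3.0 h |

| run | time / h | Qf / % | Qa / % | Qd / % |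
|---|---|---|---|---|
| theta | 0.667 | 0.4 | 96.6 | 2.6 |
| theta | 1.33 | 0.2 | 93.2 | 4.9 |
| theta | 2.00 | 0 | 91.1 | 8.4 |
| theta | 2.50 | 0 | 88.5 | 10.3 |
| theta | 3.00 | 0.7 | 86.6 | 12.6 |
| theta | 4.00 | 0 | 82.5 | 17.0 |
| eta | 0.250 | 0.5 | 94.2 | 4.4 |
| eta | 0.667 | 0 | 85.6 | 13.0 |
| eta | 1.33 | 0.6 | 73.3 | 26.3 |
| eta | 2.00 | 0.5 | 62.0 | 38.1 |
| eta | 3.00 | 0 | 44.9 | 56.1 |
| eta | 4.00 | 1.6 | 28.2 | 70.5 |
| beta | 0.667 | 0.2 | 98.8 | 1.9 |
| beta | 1.33 | 0 | 96.7 | 3.3 |
| beta | 2.00 | 0 | 94.6 | 5.1 |
| beta | 3.00 | 0.3 | 92.1 | 7.1 |
| beta | 4.00 | 0 | 91.4 | 8.9 |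

(each reading ± 0.5 percentage points)

* which of these there is most of at the end, counted by the Qa in it, west (Qa / Qf / Qd)
* which of these there is most of at the end, counted by the Qa in it, south-west (Qa / Qf / Qd)
* how much there is at the end of the one of these that leads, in percent of the Qa charged: west
* how much there is at the end of the one of these that leads, in percent of the Qa charged: south-west



So work with the fraction of Qa left, and with two times: the time of the run and the clearing time, which is the time of a late reading divided by the fraction of Qa gone by then. While the line stays straight, the fraction left is one minus the ratio of these two times. Theta gives a clearing time of 22.9 h. Beta, with twice the Qa charge at the same temperature, gives 46.5 h, which is twice as long. The pace read in mM therefore stays at 1.57 mM/h against 1.55 mM/h, which reads as zero order in Qa, although Qb differs between these two runs as well.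

Eta, hotter, gives 5.57 h. Shortening the clearing time by the same factor for each degree between theta and eta, and assuming that Qb has no effect, gives 13.3 h for west; this is the clearing time of west, the time its Qa would last at its straight-line pace. My own reckoning for west at 3.0 h is therefore 77.4 % of Qa left, and Qa leads. South-west extrapolates to 2.61 h, shorter than its run, so I expect Qd to lead there, with a remainder that a straight line can't tell.

The forecast gives Qa at 76 % for west and Qd at 93 % for south-west, on the ground that “Qd rises almost linearly, so the reaction is close to zero order and catalyst-limited”.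

West ends with Qa leading at 75.7 %, and south-west with Qd leading at 90.5 %.

    Qg → Qc + Qe (k = 1.53 /min, Ea = 99.0 kJ/mol)
    Qa + Qc ⇌ Qf (K = 150 /M, k = 43.9 /M/min, Ea = 60.0 kJ/mol, ΔH = −3.00 kJ/mol)
    Qb + Qc ⇌ Qg (K = 28.2 /M, k = 20.6 /M/min, Ea = 65.0 kJ/mol, ΔH = −4.00 kJ/mol)
    Qf → Qc + Qd (k = 0.451 /min, Ea = 91.0 kJ/mol)
    2 Qf ⇌ Qh, settled at all times (K = 8300 /M, ΔH = −90.0 kJ/mol)
    (constants at 70 °C)

West is far from rest at 3.0 h, with 75.7 % of its Qa still there, unbound. Its clearing time also serves when west is left until 8.0 h, where the line leaves 39.8 % and the flask holds 39 %. Ten times the time lies past the clearing time, and at 30.0 h west shows Qa at 0 % and Qd at >99.9 %. South-west has not come to rest either: it still holds 9.31 % of its Qa, and ten times the time adds 9.5 percentage points of Qd, which ends at 100 %.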